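Ring B is disconnected across C1–C2 and C3–C4 (target numbering), leaving an o-formyl diarylmethane and a two-carbon enoate. The key step exploits the ortho relationship on ring A of C4 (future styrenic CH, an aldehyde) and C1 (doubly benzylic CH2 carrying the pendant aryl ring): light turns them into the termini of a hydroxy-o-quinodimethane, which a chiral template made from Ti(OiPr)4 and (R,R)-TADDOL joins to allyl tiglate by an endo [4+2] cycloaddition. One operation closes ring B, forms both bonds and sets the C1 and C2 stereocentres trans. The carboxyl on C3 and the hydroxyl on C4 are traceless activators: β-lactonisation and loss of CO2 then unveil the C3=C4 double bond.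

Key step: step 2

Remark on numbering: C1–C4, C4a, C8a and the ring letters (ring A, the dimethoxybenzo ring; ring B, the dihydro ring) refer to the target. The names of 7 and 8 use their own tetralin locants, in which the carbinol carbon is C1 and the aryl-bearing carbon is C4.

Assumption: (R,R)-TADDOL, (4R,5R)-2,2-dimethyl-α,α,α′,α′-tetraphenyl-1,3-dioxolane-4,5-dimethanol, is taken to direct the dienophile to the diene face that gives 7. The sense of induction has to be confirmed on the first run, and the (S,S)-ligand takes its place if the mirror-image adduct forms.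

Step 1
Reactants: 1 3,4-dimethoxybenzyl chloride (4-(chloromethyl)-1,2-dimethoxybenzene); 2 2-bromo-4,5-dimethoxybenzaldehyde
Product: 4 2-(3,4-dimethoxybenzyl)-4,5-dimethoxybenzaldehyde, via benzylzinc chloride 3 (not isolated)
Conditions: Zn dust, LiCl, THF, 25 °C; then 2, Pd(OAc)2 (1 mol %), SPhos (2 mol %), THF, 25 °C
Reagents that add atoms: none
Why: LiCl-assisted insertion of zinc into the benzylic C–Cl bond gives a benzylzinc chloride that is too weakly nucleophilic to add to the aldehyde of 2 and is joined to its C–Br carbon by Negishi cross-coupling under Pd(OAc)2/SPhos catalysis; no stereocentre is formed.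

Step 2
Reactants: 4 2-(3,4-dimethoxybenzyl)-4,5-dimethoxybenzaldehyde; 5 allyl tiglate (prop-2-en-1-yl (E)-2-methylbut-2-enoate)
Product: 7 prop-2-en-1-yl (1S,2R,3S,4R)-4-(3,4-dimethoxyphenyl)-1-hydroxy-6,7-dimethoxy-2,3-dimethyl-1,2,3,4-tetrahydronaphthalene-2-carboxylate, via photoenol 6 (not isolated)
Conditions: Ti(OiPr)4 (1.5 equiv), (R,R)-TADDOL (1.6 equiv), 5 (3 equiv), degassed toluene, hν (366 nm), 25 °C; aqueous NaHCO3 work-up
Reagents that add atoms: none
Why: Excitation of 4 at 366 nm gives the n,π* triplet, which abstracts a doubly benzylic hydrogen (1,5-shift) and relaxes to the (E,E)-hydroxy-o-quinodimethane 6; this is bound through its oxygen to the titanium of (TADDOLato)Ti(OiPr)2, formed from Ti(OiPr)4 and (R,R)-TADDOL, which also coordinates the ester carbonyl of 5, and the two partners combine in a templated [4+2] cycloaddition that restores the aromaticity of ring A. The closest known reaction type is the Ti(OiPr)4-mediated photoenolization/Diels–Alder reaction of 2-alkylbenzaldehydes with hindered enones and enoates, including its enantioselective variant with TADDOL-type ligands. Ring B (six-membered) closes by an intermolecular suprafacial [4π+2π] cycloaddition in the endo mode, the C3–C4 and C1–C2 bonds forming in the same operation. The C1 configuration follows from the E geometry of the aryl-bearing diene terminus (aryl outside) together with the diene face selected by the chiral ligand; the C2 configuration follows from the E geometry of the tiglate and the endo orientation enforced by the Ti–O/ester chelate, which places the β-methyl group exo and hence trans to the aryl group, while the carbinol and quaternary centres (hydroxyl, ester and aryl all cis) are sacrificial. Regioselectivity (carbinol carbon to the ester-bearing carbon) is secured by the template and by the polarity of the diene, whose aryl-bearing terminus is the nucleophilic end, and enantiofacial selectivity rests on the ligand. The adduct has no chromophore at 366 nm and should therefore survive the irradiation, and the isolated allyl double bond is not a dienophile for 6.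

Step 3
Reactants: 7 prop-2-en-1-yl (1S,2R,3S,4R)-4-(3,4-dimethoxyphenyl)-1-hydroxy-6,7-dimethoxy-2,3-dimethyl-1,2,3,4-tetrahydronaphthalene-2-carboxylate
Product: 8 (1S,2R,3S,4R)-4-(3,4-dimethoxyphenyl)-1-hydroxy-6,7-dimethoxy-2,3-dimethyl-1,2,3,4-tetrahydronaphthalene-2-carboxylic acid
Conditions: Pd(PPh3)4 (5 mol %), morpholine (5 equiv), THF, 25 °C; aqueous citric acid work-up
Reagents that add atoms: none
Why: Pd(PPh3)4 inserts into the allyl–oxygen bond and morpholine captures the allyl group (Tsuji–Trost deallylation), so the hindered ester on the quaternary carbon is cleaved at the remote allyl carbon under neutral conditions that avoid retro-aldol opening of the β-hydroxy acid and leave all four stereocentres untouched.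

Step 4
Reactants: 8 (1S,2R,3S,4R)-4-(3,4-dimethoxyphenyl)-1-hydroxy-6,7-dimethoxy-2,3-dimethyl-1,2,3,4-tetrahydronaphthalene-2-carboxylic acid
Product: 10 (1R,2S)-1-(3,4-dimethoxyphenyl)-6,7-dimethoxy-2,3-dimethyl-1,2-dihydronaphthalene, via beta-lactone 9 (not isolated)
Conditions: PhSO2Cl (2 equiv), pyridine, 0 to 25 °C; then 60 °C
Reagents that add atoms: none
Why: Activation of the carboxyl group by PhSO2Cl in pyridine lets the cis carbinol hydroxyl close the β-lactone with retention, and thermal [2+2] cycloreversion of this electron-rich 4-aryl-β-lactone (β-lactone decarboxylation) expels CO2 and places the double bond regiospecifically at C3=C4, which removes the two sacrificial centres while C1 and C2, remote from the reacting atoms, keep their configuration.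

Compound list

1 | 3,4-dimethoxybenzyl chloride | COc1ccc(CCl)cc1OC | starting material
2 | 2-bromo-4,5-dimethoxybenzaldehyde | COc1cc(Br)c(C=O)cc1OC | starting material
3 | (3,4-dimethoxybenzyl)zinc chloride | COc1ccc(C[Zn]Cl)cc1OC | intermediate
4 | 2-(3,4-dimethoxybenzyl)-4,5-dimethoxybenzaldehyde | COc1ccc(Cc2cc(OC)c(OC)cc2C=O)cc1OC | intermediate
5 | allyl tiglate, prop-2-en-1-yl (E)-2-methylbut-2-enoate | C/C=C(\C)C(=O)OCC=C | starting material
6 | (E,E)-hydroxy-o-quinodimethane (photoenol of 4, hydroxyl and aryl group both outside; held on titanium through oxygen in the flask) | O/C=C1\C=C(OC)C(OC)=C/C1=C\c2ccc(OC)c(OC)c2 | intermediate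
7 | prop-2-en-1-yl (1S,2R,3S,4R)-4-(3,4-dimethoxyphenyl)-1-hydroxy-6,7-dimethoxy-2,3-dimethyl-1,2,3,4-tetrahydronaphthalene-2-carboxylate (hydroxyl, ester and aryl cis; both methyl groups on the opposite face) | COc1ccc([C@@H]2c3cc(OC)c(OC)cc3[C@H](O)[C@](C)(C(=O)OCC=C)[C@H]2C)cc1OC | intermediate
8 | (1S,2R,3S,4R)-4-(3,4-dimethoxyphenyl)-1-hydroxy-6,7-dimethoxy-2,3-dimethyl-1,2,3,4-tetrahydronaphthalene-2-carboxylic acid | COc1ccc([C@@H]2c3cc(OC)c(OC)cc3[C@H](O)[C@](C)(C(=O)O)[C@H]2C)cc1OC | intermediate
9 | cis-fused β-lactone of 8 (oxetan-2-one across the carbinol carbon and the quaternary carbon; all four stereocentres as in 8) | COc1ccc([C@@H]2c3cc(OC)c(OC)cc3[C@@H]4OC(=O)[C@]4(C)[C@H]2C)cc1OC | intermediate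
10 | (1R,2S)-1-(3,4-dimethoxyphenyl)-6,7-dimethoxy-2,3-dimethyl-1,2-dihydronaphthalene (aryl and C2 methyl trans) | COc1ccc([C@@H]2c3cc(OC)c(OC)cc3C=C(C)[C@H]2C)cc1OC | target

Total step count: 4. Longest linear sequence: 4 steps (1 and 2 to 4, then 7, 8 and 10).

Steps most likely to fail

Step 2 is the riskiest. The bulky chiral ligand may slow the cycloaddition of the trisubstituted enoate on the crowded titanium centre, and the monodentate ester may not be held rigidly enough for good enantiofacial discrimination. The fallback sets out from 4 and 5 and runs the cycloaddition with Ti(OiPr)4 alone, the ligand-free template that tolerates hindered dienophiles. It should give 7 together with its enantiomer, prop-2-en-1-yl (1R,2S,3R,4S)-4-(3,4-dimethoxyphenyl)-1-hydroxy-6,7-dimethoxy-2,3-dimethyl-1,2,3,4-tetrahydronaphthalene-2-carboxylate F1. Deallylation as in step 3 then gives 8 together with its enantiomer, (1R,2S,3R,4S)-4-(3,4-dimethoxyphenyl)-1-hydroxy-6,7-dimethoxy-2,3-dimethyl-1,2,3,4-tetrahydronaphthalene-2-carboxylic acid F2. The racemic acid is resolved by crystallisation with the enantiomer of 1-phenylethylamine whose salt with 8 proves the less soluble diastereomer. The salt of the wanted acid, 1-phenylethylammonium (1S,2R,3S,4R)-4-(3,4-dimethoxyphenyl)-1-hydroxy-6,7-dimethoxy-2,3-dimethyl-1,2,3,4-tetrahydronaphthalene-2-carboxylate F3, is collected and acidified with aqueous citric acid. The route is rejoined at 8.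

Step 4 comes second. Closure of the strained four-membered ring at the hindered tertiary carboxyl may be outrun by intermolecular acylation or by sulfonylation of the hydroxyl. The fallback sets out from 8 and activates the benzylic hydroxyl instead of the acid: PPh3 and DIAD in THF at 0 to 25 °C (Mitsunobu-type dehydrative decarboxylation). Ionisation of the oxyphosphonium group, assisted by the para methoxy group of ring A, and loss of CO2 from the neighbouring carboxylate (Grob-type fragmentation) should give the alkene directly. No new compound arises on this path (F0), and the route is rejoined at 10.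

Step 1 comes third. Wurtz-type homocoupling of the electron-rich benzyl chloride may compete during zinc insertion, and the benzylzinc reagent may add to the aldehyde. The fallback sets out from 1 and reverses the polarity of the coupling: Suzuki–Miyaura reaction of 1 with commercial (2-formyl-4,5-dimethoxyphenyl)boronic acid (COc1cc(C=O)c(B(O)O)cc1OC) under Pd(OAc)2, SPhos and K3PO4 in toluene at 60 °C, with no benzylic organometallic involved. No new compound arises on this path (F0), and the route is rejoined at 4.

Further compounds
F0 | step 1 | none | none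
F1 | step 2 | prop-2-en-1-yl (1R,2S,3R,4S)-4-(3,4-dimethoxyphenyl)-1-hydroxy-6,7-dimethoxy-2,3-dimethyl-1,2,3,4-tetrahydronaphthalene-2-carboxylate | COc1ccc([C@H]2c3cc(OC)c(OC)cc3[C@@H](O)[C@@](C)(C(=O)OCC=C)[C@@H]2C)cc1OC
F2 | step 2 | (1R,2S,3R,4S)-4-(3,4-dimethoxyphenyl)-1-hydroxy-6,7-dimethoxy-2,3-dimethyl-1,2,3,4-tetrahydronaphthalene-2-carboxylic acid | COc1ccc([C@H]2c3cc(OC)c(OC)cc3[C@@H](O)[C@@](C)(C(=O)O)[C@@H]2C)cc1OC
F3 | step 2 | 1-phenylethylammonium (1S,2R,3S,4R)-4-(3,4-dimethoxyphenyl)-1-hydroxy-6,7-dimethoxy-2,3-dimethyl-1,2,3,4-tetrahydronaphthalene-2-carboxylate (hand of the amine not drawn) | COc1ccc([C@@H]2c3cc(OC)c(OC)cc3[C@H](O)[C@](C)(C(=O)[O-])[C@H]2C)cc1OC.CC([NH3+])c1ccccc1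
F0 | step 4 | none | none
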